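A direct plan would build ring A as the ortho-silylaryl triflate A1 in five steps from a dihydroxybenzaldehyde, set its aryne free with fluoride and let it insert into the acyl C–O bond of the caesium arylpropiolate A2 to give the 2-hydroxyaryl ynone A3.
A secondary amine would then close ring C at O1–C2 to the 5-O-tosyl flavone A4; aqueous hydroxide would remove the tosyl group and hydrogenolysis the two benzyl groups.
Weakest points of such a plan:
- The aryne insertion: the aryne is flanked by a tosyloxy and a methoxy group, both σ-acceptors, so the carboxylate could add at either end (8-methoxy or 6-methoxy series); protonation of the aryl anion and loss of CO2 from the propiolate would compete with the acyl shift.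
- The five-step run-up to A1 (benzylation, tosylation, Baeyer–Villiger oxidation, bromination, retro-Brook shift with triflation) would only move substituents around a benzene ring and form no bond of the skeleton.
- The late detosylation of A4 with warm aqueous hydroxide: hydroxide can add to C2 of the γ-pyrone, open ring C to the 1,3-diketone and let it close again through the other phenol, which would scramble the 8-methoxy pattern.

**Retrosynthetic overview** (flavone numbering: O1, C2–C4, C4a, C5–C8, C8a; primed numbers for ring B)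
Ring A (C4a–C5–C6–C7–C8–C8a) carries oxygen on the alternate carbons C5, C7 and C8a, the mark of a polyketide ring. It is therefore made last, cut at C5–C6 and C7–C8, back to the monocyclic γ-pyrone 9 (rings C and B) with a CH2OMe group on the future C8a, a methyl ester on the future C4a, and an acetyl unit for C6–C7.
Ring C is cut at C4–C4a and O1–C2: C-acylation of methyl 4-methoxyacetoacetate 6 by the ring B propiolic acid 5, then 6-endo closure. The ketone oxygen of 6 becomes O1 and its CH2OMe carbon becomes C8.
Order of rings: ring B is bought, ring C closes in step 4, ring A in step 6; hydrogenolysis of the one benzyl ether (O2') ends the route.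
No aryne and no choice between 8- and 6-methoxy arises, because O1–C8a and C8–OMe are bonded before ring A exists. There is no run-up on a benzene ring, and no tosyl or benzyl group on ring A: 5-OH and 7-OH are born free from an ester and a ketone carbonyl, so the flavone never meets hydroxide.

Key step: step 6

Remark: the target has no stereocentre; 11 is formed and used as the racemate, and 6 and 1-acetylbenzotriazole are taken as commercial.

Step 1
Reactants: 1 2-hydroxy-4,5-dimethoxybenzaldehyde
Product: 2 2-(benzyloxy)-4,5-dimethoxybenzaldehyde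
Conditions: BnBr (1.2 equiv), K2CO3 (1.5 equiv), DMF, rt
Reagents that add atoms: benzyl bromide, BrCc1ccccc1
Why: Williamson etherification of the only phenol gives a benzyl ether that withstands butyllithium and the lithium amide bases used later and is removed last by hydrogenolysis.

Step 2
Reactants: 2 2-(benzyloxy)-4,5-dimethoxybenzaldehyde
Product: 3 1-(benzyloxy)-2-(2,2-dibromoethenyl)-4,5-dimethoxybenzene
Conditions: CBr4 (2 equiv), PPh3 (4 equiv), CH2Cl2, 0 °C
Reagents that add atoms: carbon tetrabromide, BrC(Br)(Br)Br
Why: First stage of the Corey–Fuchs reaction, a Wittig-type dibromo-olefination of the aldehyde by the ylide formed from PPh3 and CBr4.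

Step 3
Reactants: 3 1-(benzyloxy)-2-(2,2-dibromoethenyl)-4,5-dimethoxybenzene
Product: 5 3-[2-(benzyloxy)-4,5-dimethoxyphenyl]prop-2-ynoic acid, via lithium acetylide 4 (not isolated)
Conditions: n-BuLi (2.2 equiv), THF, −78 °C → 0 °C; CO2 (g), −78 °C → rt; 1 M HCl
Reagents that add atoms: carbon dioxide, O=C=O
Why: Second stage of the Corey–Fuchs reaction (bromine–lithium exchange, Fritsch–Buttenberg–Wiechell shift and deprotonation to the acetylide 4), followed by carboxylation of the acetylide with CO2.

Step 4
Reactants: 5 3-[2-(benzyloxy)-4,5-dimethoxyphenyl]prop-2-ynoic acid; 6 methyl 4-methoxy-3-oxobutanoate (methyl 4-methoxyacetoacetate)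
Product: 9 methyl 6-[2-(benzyloxy)-4,5-dimethoxyphenyl]-2-(methoxymethyl)-4-oxo-4H-pyran-3-carboxylate, via acid chloride 7 (not isolated), via C-acylated keto ester 8 (not isolated)
Conditions: (COCl)2 (1.2 equiv), DMF (cat.), CH2Cl2, 0 °C → rt, then evaporation; 6 (1.1 equiv), MgCl2 (1.2 equiv), pyridine (2.5 equiv), CH2Cl2, 0 °C, then 7 added at −20 °C → rt; then Et3N (0.2 equiv), 40 °C
Reagents that add atoms: none
Why: Magnesium-chelate C-acylation of the β-keto ester (Rathke-type soft enolisation) by the ynoyl chloride 7 gives the enolised 2-acyl keto ester 8, whose methoxyacetyl enol oxygen adds to the β-carbon of the ynone in a 6-endo-dig oxa-Michael closure, the classical way from acylated acetoacetates and arylpropiolyl chlorides to 4-pyranone-3-carboxylates; this forms C4–C4a and O1–C2, and because the ketone of 6 is the only enolisable carbonyl that can reach the alkyne, O1 ends up on the carbon that carries the CH2OMe group (the future C8a–C8).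

Step 5
Reactants: 9 methyl 6-[2-(benzyloxy)-4,5-dimethoxyphenyl]-2-(methoxymethyl)-4-oxo-4H-pyran-3-carboxylate
Product: 11 methyl 6-[2-(benzyloxy)-4,5-dimethoxyphenyl]-2-(1-methoxy-2-oxopropyl)-4-oxo-4H-pyran-3-carboxylate (racemate), via lithium dienolate 10 (not isolated)
Conditions: LiN(SiMe3)2 (2.2 equiv), THF, −78 °C; 1-acetylbenzotriazole (1.3 equiv), −78 °C → −20 °C; cold 1 M HCl
Reagents that add atoms: 1-acetyl-1H-benzotriazole, CC(=O)n1nnc2ccccc21
Why: The CH2OMe protons are vinylogous to the C4 ketone and to the ester, so LiN(SiMe3)2 gives the extended enolate 10, which is acylated at its exocyclic carbon (vinylogous Claisen-type C-acylation, as known for the lateral anions of 2-alkyl-4-pyranones and 2-methylchromones; N-acylbenzotriazoles are C-selective acyl donors for lithium enolates) to form C7–C8; the second equivalent of base takes up the more acidic product, and the new stereocentre at C8 is formed without control and is erased in step 6.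

Step 6
Reactants: 11 methyl 6-[2-(benzyloxy)-4,5-dimethoxyphenyl]-2-(1-methoxy-2-oxopropyl)-4-oxo-4H-pyran-3-carboxylate (racemate)
Product: 13 2-[2-(benzyloxy)-4,5-dimethoxyphenyl]-5,7-dihydroxy-8-methoxy-4H-chromen-4-one, via dilithium dianion 12 (not isolated)
Conditions: LiN(i-Pr)2 (3.3 equiv), THF, −78 °C → 0 °C; 1 M HCl
Reagents that add atoms: none
Why: The first equivalent of LiN(i-Pr)2 removes the acidic C8–H and a second one an acetyl CH3 proton, so that the dianion 12 carries its most nucleophilic site on C6; this carbon attacks the C5 ester carbonyl, methoxide leaves, and the cyclohexenedione so formed enolises at once to the aromatic 5,7-diol (intramolecular Claisen condensation with aromatisation, forming C5–C6). The closest known reactions are the base-mediated closure of 2-(2-oxopropyl)benzoates, made by lateral acylation of ortho-toluates, to naphthalene-1,3-diols, and the Claisen folding of triketo esters to acylphloroglucinols. Ring A closes in the 6-exo-trig mode onto the ester; no stereocentre is formed, and the one at C8 of 11 becomes sp2. The step needs C-acylation by C6 and not O-acylation by the C7 enolate oxygen (which would give a fused 2-pyranone), and it needs the γ-pyrone to survive the base: the dianion puts the charge on carbon, and the pyranone is shielded because it is part of the enolate. Attack of C6 on the C4 ketone would give only a bridged, reversible aldolate, so the ester carbon is the one productive acceptor. The 8-methoxy pattern cannot scramble, because O1–C8a and C8–OMe are in place before C5 bears an oxygen.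

Step 7
Reactants: 13 2-[2-(benzyloxy)-4,5-dimethoxyphenyl]-5,7-dihydroxy-8-methoxy-4H-chromen-4-one
Product: 14 5,7-dihydroxy-2-(2-hydroxy-4,5-dimethoxyphenyl)-8-methoxy-4H-chromen-4-one
Conditions: H2 (1 atm), 10% Pd/C (palladium metal on carbon), EtOAc–MeOH, rt
Reagents that add atoms: none
Why: Catalytic hydrogenolysis of the single benzyl ether over palladium on carbon, under which the conjugated C2=C3 bond of a flavone is not expected to be reduced at atmospheric pressure and room temperature.

**Compound list**

1 | 2-hydroxy-4,5-dimethoxybenzaldehyde | COc1cc(O)c(C=O)cc1OC | starting material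
2 | 2-(benzyloxy)-4,5-dimethoxybenzaldehyde | COc1cc(OCc2ccccc2)c(C=O)cc1OC | intermediate
3 | 1-(benzyloxy)-2-(2,2-dibromoethenyl)-4,5-dimethoxybenzene | COc1cc(OCc2ccccc2)c(C=C(Br)Br)cc1OC | intermediate
4 | lithium [2-(benzyloxy)-4,5-dimethoxyphenyl]acetylide | [Li]C#Cc1cc(OC)c(OC)cc1OCc1ccccc1 | intermediate
5 | 3-[2-(benzyloxy)-4,5-dimethoxyphenyl]prop-2-ynoic acid | OC(=O)C#Cc1cc(OC)c(OC)cc1OCc1ccccc1 | intermediate
6 | methyl 4-methoxy-3-oxobutanoate | COCC(=O)CC(=O)OC | starting material
7 | 3-[2-(benzyloxy)-4,5-dimethoxyphenyl]prop-2-ynoyl chloride | ClC(=O)C#Cc1cc(OC)c(OC)cc1OCc1ccccc1 | intermediate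
8 | methyl 5-[2-(benzyloxy)-4,5-dimethoxyphenyl]-2-(methoxyacetyl)-3-oxopent-4-ynoate (enolised; drawn as the triketo tautomer) | COCC(=O)C(C(=O)OC)C(=O)C#Cc1cc(OC)c(OC)cc1OCc1ccccc1 | intermediate
9 | methyl 6-[2-(benzyloxy)-4,5-dimethoxyphenyl]-2-(methoxymethyl)-4-oxo-4H-pyran-3-carboxylate | COCc1oc(-c2cc(OC)c(OC)cc2OCc2ccccc2)cc(=O)c1C(=O)OC | intermediate
10 | lithium 6-[2-(benzyloxy)-4,5-dimethoxyphenyl]-3-(methoxycarbonyl)-2-(methoxymethylidene)-2H-pyran-4-olate (alkene geometry not defined) | [Li+].COC=C1OC(=CC([O-])=C1C(=O)OC)c1cc(OC)c(OC)cc1OCc1ccccc1 | intermediate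
11 | methyl 6-[2-(benzyloxy)-4,5-dimethoxyphenyl]-2-(1-methoxy-2-oxopropyl)-4-oxo-4H-pyran-3-carboxylate (racemate) | COC(C(C)=O)c1oc(-c2cc(OC)c(OC)cc2OCc2ccccc2)cc(=O)c1C(=O)OC | intermediate
12 | dilithium 6-[2-(benzyloxy)-4,5-dimethoxyphenyl]-3-(methoxycarbonyl)-2-(1-methoxy-2-oxidoprop-2-en-1-ylidene)-2H-pyran-4-olate (alkene geometry not defined) | [Li+].[Li+].COC(C(=C)[O-])=C1OC(=CC([O-])=C1C(=O)OC)c1cc(OC)c(OC)cc1OCc1ccccc1 | intermediate
13 | 2-[2-(benzyloxy)-4,5-dimethoxyphenyl]-5,7-dihydroxy-8-methoxy-4H-chromen-4-one | COc1cc(OCc2ccccc2)c(-c2cc(=O)c3c(O)cc(O)c(OC)c3o2)cc1OC | intermediate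
14 | 5,7-dihydroxy-2-(2-hydroxy-4,5-dimethoxyphenyl)-8-methoxy-4H-chromen-4-one | COc1cc(O)c(-c2cc(=O)c3c(O)cc(O)c(OC)c3o2)cc1OC | target

Total step count: 7. Longest linear sequence: 7 steps (1 → 14); 6 enters as a purchased building block in step 4.

**Steps most likely to fail**

Step 6 (Claisen closure of ring A). The C7 enolate oxygen could acylate in place of C6 and give a fused 2-pyranone, the second deprotonation could be incomplete, or the base could open the pyranone. The fallback closes ring A at C7–C8 instead of C5–C6, with the stabilised lateral carbanion as the nucleophile. It sets out from 9: the methyl ester would be cleaved with Me3SnOH (1,2-dichloroethane, 80 °C) to 6-[2-(benzyloxy)-4,5-dimethoxyphenyl]-2-(methoxymethyl)-4-oxo-4H-pyran-3-carboxylic acid F1. The acid would be activated with 1,1'-carbonyldiimidazole and extended with Mg(O2CCH2CO2Me)2 (Masamune homologation) to methyl 3-{6-[2-(benzyloxy)-4,5-dimethoxyphenyl]-2-(methoxymethyl)-4-oxo-4H-pyran-3-yl}-3-oxopropanoate F2. NaH (3 equiv, THF, 0 °C → 60 °C) would then effect a Dieckmann condensation of the C8 carbanion onto the C7 ester, with aromatisation, and the route would be rejoined at 13.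

Step 5 (lateral acylation). The extended enolate could be acylated on oxygen, be quenched by proton transfer from the more acidic product, or react too slowly with the acyl donor. The fallback reaches the ketone by aldol addition and oxidation instead of acylation. It sets out from 9: the lithium dienolate 10 would add to acetaldehyde (vinylogous aldol), and the aldolate would be trapped at −78 °C with Et3SiCl before it can lactonise onto the neighbouring ester, to give methyl 6-[2-(benzyloxy)-4,5-dimethoxyphenyl]-2-{1-methoxy-2-[(triethylsilyl)oxy]propyl}-4-oxo-4H-pyran-3-carboxylate F3 (racemic mixture of diastereomers). Jones oxidation (CrO3, H2SO4, acetone, 0 °C), which converts silyl ethers of secondary alcohols directly into ketones, would give 11.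

Step 4 (C-acylation and pyranone closure). Chloride or the amine base could add to the electron-rich ynoyl chloride, the triacylmethane 8 could lose an acyl group to a nucleophile, or the ring closure could stall. The fallback replaces the alkyne by a β-chloroalkene, so that ring C closes by addition–elimination instead of addition to a triple bond. It sets out from 5: LiCl in acetic acid (70 °C) would add HCl across the triple bond to give (Z)-3-[2-(benzyloxy)-4,5-dimethoxyphenyl]-3-chloroprop-2-enoic acid F4. Oxalyl chloride would convert it into (Z)-3-[2-(benzyloxy)-4,5-dimethoxyphenyl]-3-chloroprop-2-enoyl chloride F5, which would C-acylate the magnesium enolate of 6 to methyl (Z)-5-[2-(benzyloxy)-4,5-dimethoxyphenyl]-5-chloro-2-(methoxyacetyl)-3-oxopent-4-enoate F6. The enol oxygen would then replace the vinylic chloride (6-endo-trig addition–elimination, Et3N), and the route would be rejoined at 9.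

**Further compounds**

F1 | step 6 | 6-[2-(benzyloxy)-4,5-dimethoxyphenyl]-2-(methoxymethyl)-4-oxo-4H-pyran-3-carboxylic acid | COCc1oc(-c2cc(OC)c(OC)cc2OCc2ccccc2)cc(=O)c1C(=O)O
F2 | step 6 | methyl 3-{6-[2-(benzyloxy)-4,5-dimethoxyphenyl]-2-(methoxymethyl)-4-oxo-4H-pyran-3-yl}-3-oxopropanoate | COCc1oc(-c2cc(OC)c(OC)cc2OCc2ccccc2)cc(=O)c1C(=O)CC(=O)OC
F3 | step 5 | methyl 6-[2-(benzyloxy)-4,5-dimethoxyphenyl]-2-{1-methoxy-2-[(triethylsilyl)oxy]propyl}-4-oxo-4H-pyran-3-carboxylate (racemic mixture of diastereomers) | COC(C(C)O[Si](CC)(CC)CC)c1oc(-c2cc(OC)c(OC)cc2OCc2ccccc2)cc(=O)c1C(=O)OC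
F4 | step 4 | (Z)-3-[2-(benzyloxy)-4,5-dimethoxyphenyl]-3-chloroprop-2-enoic acid | OC(=O)/C=C(\Cl)c1cc(OC)c(OC)cc1OCc1ccccc1
F5 | step 4 | (Z)-3-[2-(benzyloxy)-4,5-dimethoxyphenyl]-3-chloroprop-2-enoyl chloride | ClC(=O)/C=C(\Cl)c1cc(OC)c(OC)cc1OCc1ccccc1
F6 | step 4 | methyl (Z)-5-[2-(benzyloxy)-4,5-dimethoxyphenyl]-5-chloro-2-(methoxyacetyl)-3-oxopent-4-enoate | COCC(=O)C(C(=O)OC)C(=O)/C=C(\Cl)c1cc(OC)c(OC)cc1OCc1ccccc1
A1 | direct plan | 4-(benzyloxy)-3-methoxy-6-(tosyloxy)-2-(trimethylsilyl)phenyl trifluoromethanesulfonate | COc1c([Si](C)(C)C)c(OS(=O)(=O)C(F)(F)F)c(OS(=O)(=O)c2ccc(C)cc2)cc1OCc1ccccc1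
A2 | direct plan | caesium 3-[2-(benzyloxy)-4,5-dimethoxyphenyl]prop-2-ynoate | [Cs+].[O-]C(=O)C#Cc1cc(OC)c(OC)cc1OCc1ccccc1
A3 | direct plan | 1-[4-(benzyloxy)-2-hydroxy-3-methoxy-6-(tosyloxy)phenyl]-3-[2-(benzyloxy)-4,5-dimethoxyphenyl]prop-2-yn-1-one | COc1cc(OCc2ccccc2)c(C#CC(=O)c2c(OS(=O)(=O)c3ccc(C)cc3)cc(OCc3ccccc3)c(OC)c2O)cc1OC
A4 | direct plan | 7-(benzyloxy)-2-[2-(benzyloxy)-4,5-dimethoxyphenyl]-8-methoxy-4-oxo-4H-chromen-5-yl 4-methylbenzenesulfonate | COc1cc(OCc2ccccc2)c(-c2cc(=O)c3c(OS(=O)(=O)c4ccc(C)cc4)cc(OCc4ccccc4)c(OC)c3o2)cc1OC
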